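The benzene ring of the indole is disconnected at C5–C6. Its four non-fusion carbons are carried by two alkenyl arms on adjacent carbons of an N-tosyl-2,3-dibromopyrrole: a 1-bromovinyl arm (future C4–Br and C5–H) and a 2,2-dibromovinyl arm (future C7–H and C6–Br). Heating this pentabromo triene should trigger a 6π-electrocyclisation across the pyrrole C3a=C7a bond and, by loss of HBr from C5/C6, aromatise the new ring, so one operation forms the carbocycle and delivers the complete 2,3,4,6-bromine pattern. The arms come from a 3-acetylpyrrole-2-carbaldehyde; detosylation finishes the synthesis.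

Key step: step 6

Remark: the target is read as 2,3,4,6-tetrabromo-1H-indole. Every compound in the route is achiral, so no stereodescriptors are needed. The N-tosyl group is kept as the spectator protecting group through the key step.

Step 1
Reactants: 1 3-bromo-1H-pyrrole-2-carbaldehyde; 2 tributyl(1-ethoxyvinyl)stannane
Product: 4 3-acetyl-1H-pyrrole-2-carbaldehyde, via 3-(1-ethoxyethenyl)-1H-pyrrole-2-carbaldehyde 3 (not isolated)
Conditions: PdCl2(PPh3)2 (5 mol %), 1,4-dioxane, 100 °C; then 1 M aq. HCl, THF, rt
Reagents that add atoms: tributyl(1-ethoxyvinyl)stannane 2, CCCC[Sn](CCCC)(CCCC)C(=C)OCC; water, O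
Why: Stille coupling at the C3 bromide, which the ortho formyl group activates toward oxidative addition to zerovalent palladium, needs no base and so tolerates the free N–H, and mild aqueous acid then hydrolyses the enol ether to the methyl ketone.

Step 2
Reactants: 4 3-acetyl-1H-pyrrole-2-carbaldehyde
Product: 5 3-acetyl-4,5-dibromo-1H-pyrrole-2-carbaldehyde
Conditions: NBS (2.1 equiv), DMF, 0 °C to rt, dark
Reagents that add atoms: N-bromosuccinimide, O=C1CCC(=O)N1Br
Why: Electrophilic aromatic bromination of the N–H pyrrole can only take place at the two open ring carbons C4 and C5, and NBS in DMF without added acid should favour ring substitution over bromination of the acetyl methyl group.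

Step 3
Reactants: 5 3-acetyl-4,5-dibromo-1H-pyrrole-2-carbaldehyde
Product: 6 3-acetyl-4,5-dibromo-1-tosyl-1H-pyrrole-2-carbaldehyde
Conditions: NaH (1.1 equiv), THF, 0 °C; then TsCl (1.2 equiv), 0 °C to rt
Reagents that add atoms: p-toluenesulfonyl chloride, Cc1ccc(cc1)S(=O)(=O)Cl
Why: N-Sulfonylation of the sodium pyrrolide (the N–H is by far the most acidic site) installs an electron-withdrawing group that stabilises the polybrominated pyrrole and makes the aldehyde a normal electrophile for the olefination.

Step 4
Reactants: 6 3-acetyl-4,5-dibromo-1-tosyl-1H-pyrrole-2-carbaldehyde; 7 carbon tetrabromide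
Product: 8 1-[4,5-dibromo-2-(2,2-dibromoethenyl)-1-tosyl-1H-pyrrol-3-yl]ethan-1-one
Conditions: 7 (2 equiv), PPh3 (2 equiv), Zn dust (2 equiv), CH2Cl2, rt (ylide pre-formed); then 6, 0 °C to rt
Reagents that add atoms: carbon tetrabromide 7, BrC(Br)(Br)Br
Why: Ramirez dibromo-olefination (first stage of the Corey–Fuchs sequence) with Ph3P=CBr2 should be selective for the aldehyde, because this stabilised ylide reacts only sluggishly with a hindered aryl methyl ketone at or below room temperature.

Step 5
Reactants: 8 1-[4,5-dibromo-2-(2,2-dibromoethenyl)-1-tosyl-1H-pyrrol-3-yl]ethan-1-one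
Product: 9 2,3-dibromo-4-(1-bromoethenyl)-5-(2,2-dibromoethenyl)-1-tosyl-1H-pyrrole
Conditions: (PhO)3P (1.3 equiv), Br2 (1.2 equiv), CH2Cl2, −60 °C; then Et3N (1.5 equiv) and 8, −60 °C to 40 °C
Reagents that add atoms: bromine, BrBr
Why: Dehydrative bromination of an enolisable ketone with the triphenyl phosphite–bromine adduct and Et3N (oxyphosphonium formation, bromide delivery, elimination) gives the 1-bromoalkene without free bromine, so the dibromoalkene and the N-sulfonyl group should survive.

Step 6
Reactants: 9 2,3-dibromo-4-(1-bromoethenyl)-5-(2,2-dibromoethenyl)-1-tosyl-1H-pyrrole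
Product: 11 2,3,4,6-tetrabromo-1-tosyl-1H-indole, via 2,3,4,6,6-pentabromo-1-tosyl-5,6-dihydroindole 10 (not isolated)
Conditions: 2,6-lutidine (2 equiv), BHT (5 mol %), degassed 1,2-dichlorobenzene (0.02 M), 170 °C, sealed tube, dark
Reagents that add atoms: none
Why: Proposed new method: on heating, the s-cis,s-cis rotamer of the triene C5H2=C4(Br)–C3a=C7a–C7H=C6Br2 should undergo a thermal disrotatory 6π-electrocyclisation that closes the six-membered ring through the new C5–C6 bond and gives 10, in which the former pyrrole C3a=C7a bond has become the two exocyclic alkenes C3a=C4 and C7=C7a. One C6 bromide of 10 is allylic and the C5 hydrogens are allylic as well, so ionisation or lutidine-assisted 1,2-elimination removes HBr across C5–C6, both rings become aromatic and the reversible closure is drained toward 11. The closest known reaction type is the thermal 6π-electrocyclisation of 2,3-dialkenylpyrroles and 2,3-dialkenylindoles followed by dehydrogenation or loss of HX to indoles and carbazoles; a gem-dibromo terminus as internal leaving group on a perbrominated N-sulfonylpyrrole has not been shown. No stereocentre is created, because C5 is CH2 and C6 is CBr2 in 10 and both end as sp2 carbons. Regiochemistry is not at issue since the two arms are locked on adjacent ring carbons, and the chemoselectivity needed, loss of HBr and not of Br2, follows from the CH2 terminus carrying the only sp3 C–H next to CBr2. The N-tosyl group lowers the aromatic stabilisation that the pyrrole must give up and steers the CBr2 end away from nitrogen toward the bromovinyl arm, while 2,6-lutidine traps HBr without attacking the vinyl bromides.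

Step 7
Reactants: 11 2,3,4,6-tetrabromo-1-tosyl-1H-indole
Product: 12 2,3,4,6-tetrabromo-1H-indole
Conditions: Cs2CO3 (3 equiv), THF/MeOH (2:1), rt, dark; then aq. NH4Cl
Reagents that add atoms: none
Why: Nucleophilic N–S cleavage by methoxide (Cs2CO3/MeOH detosylation) should be fast because the tetrabromoindolide is a good leaving group, and the mild non-reducing conditions leave all four C–Br bonds untouched.

Compound list
1 | 3-bromo-1H-pyrrole-2-carbaldehyde | O=Cc1[nH]ccc1Br | starting material
2 | tributyl(1-ethoxyvinyl)stannane | CCCC[Sn](CCCC)(CCCC)C(=C)OCC | starting material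
3 | 3-(1-ethoxyethenyl)-1H-pyrrole-2-carbaldehyde | CCOC(=C)c1cc[nH]c1C=O | intermediate (not isolated)
4 | 3-acetyl-1H-pyrrole-2-carbaldehyde | CC(=O)c1cc[nH]c1C=O | intermediate
5 | 3-acetyl-4,5-dibromo-1H-pyrrole-2-carbaldehyde | CC(=O)c1c(Br)c(Br)[nH]c1C=O | intermediate
6 | 3-acetyl-4,5-dibromo-1-tosyl-1H-pyrrole-2-carbaldehyde | Cc1ccc(cc1)S(=O)(=O)n1c(Br)c(Br)c(C(C)=O)c1C=O | intermediate
7 | carbon tetrabromide | BrC(Br)(Br)Br | starting material
8 | 1-[4,5-dibromo-2-(2,2-dibromoethenyl)-1-tosyl-1H-pyrrol-3-yl]ethan-1-one | Cc1ccc(cc1)S(=O)(=O)n1c(Br)c(Br)c(C(C)=O)c1C=C(Br)Br | intermediate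
9 | 2,3-dibromo-4-(1-bromoethenyl)-5-(2,2-dibromoethenyl)-1-tosyl-1H-pyrrole | Cc1ccc(cc1)S(=O)(=O)n1c(Br)c(Br)c(C(Br)=C)c1C=C(Br)Br | intermediate
10 | 2,3,4,6,6-pentabromo-1-tosyl-5,6-dihydro-1H-indole (double bonds C2=C3, C3a=C4, C7=C7a) | Cc1ccc(cc1)S(=O)(=O)N1C(Br)=C(Br)C2=C(Br)CC(Br)(Br)C=C12 | intermediate (not isolated)
11 | 2,3,4,6-tetrabromo-1-tosyl-1H-indole | Cc1ccc(cc1)S(=O)(=O)n1c(Br)c(Br)c2c(Br)cc(Br)cc21 | intermediate
12 | 2,3,4,6-tetrabromo-1H-indole | Brc1cc(Br)c2c(Br)c(Br)[nH]c2c1 | target

Total step count: 7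
Longest linear sequence: 7 steps (1 to 12)

Steps most likely to fail

Step 6. Ring closure may be too slow relative to thermal degradation. The inward bromine of the CBr2 terminus and the C3 bromine beside the bromovinyl arm crowd the helical transition state. At the temperature then needed, C–Br homolysis, dehydrobromination of an arm to a bromoalkyne or oligomerisation can take over. The closure is also reversible, so slow HBr loss would return the triene.

The fallback sets out from 6 and comes back at 11. It uses the established electrocyclisation–dehydrogenation of 2,3-dialkenylpyrroles and brings in the C6 bromine afterwards.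
- Chemoselective Wittig methylenation of the aldehyde (Ph3P=CH2, THF, −78 °C) should give 1-(4,5-dibromo-2-ethenyl-1-tosylpyrrol-3-yl)ethanone F1.
- The ketone is converted as in step 5 into 2,3-dibromo-4-(1-bromoethenyl)-5-ethenyl-1-tosylpyrrole F2.
- Heating F2 in 1,2-dichlorobenzene should close it to 2,3,4-tribromo-1-tosyl-5,6-dihydroindole F3, which is dehydrogenated in the same flask with DDQ to 2,3,4-tribromo-1-tosylindole F4.
- Sterically governed C–H borylation ([Ir(OMe)(cod)]2, 4,4'-di-tert-butyl-2,2'-bipyridine, B2pin2, THF, 80 °C) should occur at C6, the only benzo C–H without an ortho substituent, and give 2,3,4-tribromo-6-(4,4,5,5-tetramethyl-1,3,2-dioxaborolan-2-yl)-1-tosylindole F5.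
- Bromodeboronation with CuBr2 in MeOH/H2O at 80 °C then delivers 11.

Step 5. Activation of the carbonyl group may stall, because the ketone is twisted between two ortho substituents and is electron-poor, or bromine may be transferred to the dibromoalkene.

The fallback sets out from 8 and comes back at 9 by a Barton-type oxidative route through a diazo intermediate instead of dehydrative bromination.
- Condensation with 1,2-bis(tert-butyldimethylsilyl)hydrazine and catalytic Sc(OTf)3 should give the N-silyl hydrazone 1-[4,5-dibromo-2-(2,2-dibromoethenyl)-1-tosylpyrrol-3-yl]ethanone N-(tert-butyldimethylsilyl)hydrazone F6.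
- Br2 and 2-tert-butyl-1,1,3,3-tetramethylguanidine in CH2Cl2 at −78 °C to rt convert F6 into the vinyl bromide 9 with loss of dinitrogen.

Step 2. The second bromination, at the β-position of a doubly acylated ring, may stall while bromination of the acetyl methyl group sets in.

The fallback sets out from 4 and comes back at 12. It postpones the β-bromine to the indole stage, where C3 is the innately nucleophilic position.
- NBS (1 equiv) brominates only the α-carbon and should give 3-acetyl-5-bromo-1H-pyrrole-2-carbaldehyde F7.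
- The conditions of steps 3 to 5 then give in turn 3-acetyl-5-bromo-1-tosylpyrrole-2-carbaldehyde F8, 1-[5-bromo-2-(2,2-dibromoethenyl)-1-tosylpyrrol-3-yl]ethanone F9 and 2-bromo-4-(1-bromoethenyl)-5-(2,2-dibromoethenyl)-1-tosylpyrrole F10.
- Under the conditions of step 6, F10 should close to 2,4,6,6-tetrabromo-1-tosyl-5,6-dihydroindole F11 and lose HBr to give 2,4,6-tribromo-1-tosylindole F12. This closure is less crowded than in the main route.
- Detosylation as in step 7 gives 2,4,6-tribromo-1H-indole F13, and NBS (1 equiv, THF, −78 °C to 0 °C) brominates C3 to give 12.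

Further compounds
F1 | step 6 | 1-(4,5-dibromo-2-ethenyl-1-tosylpyrrol-3-yl)ethanone | Cc1ccc(cc1)S(=O)(=O)n1c(Br)c(Br)c(C(C)=O)c1C=C
F2 | step 6 | 2,3-dibromo-4-(1-bromoethenyl)-5-ethenyl-1-tosylpyrrole | Cc1ccc(cc1)S(=O)(=O)n1c(Br)c(Br)c(C(Br)=C)c1C=C
F3 | step 6 | 2,3,4-tribromo-1-tosyl-5,6-dihydroindole | Cc1ccc(cc1)S(=O)(=O)N1C(Br)=C(Br)C2=C(Br)CCC=C12
F4 | step 6 | 2,3,4-tribromo-1-tosylindole | Cc1ccc(cc1)S(=O)(=O)n1c(Br)c(Br)c2c(Br)cccc21
F5 | step 6 | 2,3,4-tribromo-6-(4,4,5,5-tetramethyl-1,3,2-dioxaborolan-2-yl)-1-tosylindole | Cc1ccc(cc1)S(=O)(=O)n1c(Br)c(Br)c2c(Br)cc(cc21)B1OC(C)(C)C(C)(C)O1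
F6 | step 5 | 1-[4,5-dibromo-2-(2,2-dibromoethenyl)-1-tosylpyrrol-3-yl]ethanone N-(tert-butyldimethylsilyl)hydrazone | Cc1ccc(cc1)S(=O)(=O)n1c(Br)c(Br)c(C(C)=NN[Si](C)(C)C(C)(C)C)c1C=C(Br)Br
F7 | step 2 | 3-acetyl-5-bromo-1H-pyrrole-2-carbaldehyde | CC(=O)c1cc(Br)[nH]c1C=O
F8 | step 2 | 3-acetyl-5-bromo-1-tosylpyrrole-2-carbaldehyde | Cc1ccc(cc1)S(=O)(=O)n1c(Br)cc(C(C)=O)c1C=O
F9 | step 2 | 1-[5-bromo-2-(2,2-dibromoethenyl)-1-tosylpyrrol-3-yl]ethanone | Cc1ccc(cc1)S(=O)(=O)n1c(Br)cc(C(C)=O)c1C=C(Br)Br
F10 | step 2 | 2-bromo-4-(1-bromoethenyl)-5-(2,2-dibromoethenyl)-1-tosylpyrrole | Cc1ccc(cc1)S(=O)(=O)n1c(Br)cc(C(Br)=C)c1C=C(Br)Br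
F11 | step 2 | 2,4,6,6-tetrabromo-1-tosyl-5,6-dihydroindole | Cc1ccc(cc1)S(=O)(=O)N1C(Br)=CC2=C(Br)CC(Br)(Br)C=C12
F12 | step 2 | 2,4,6-tribromo-1-tosylindole | Cc1ccc(cc1)S(=O)(=O)n1c(Br)cc2c(Br)cc(Br)cc21
F13 | step 2 | 2,4,6-tribromo-1H-indole | Brc1cc(Br)c2cc(Br)[nH]c2c1
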